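Cuts, in flavone numbering: first the three O-CH3 bonds on ring B, then O1-C2 of ring C. This leaves a C2-amino/C4-keto enaminone, whose nitrogen and C4 oxygen are rejoined as the N-O bond of an isoxazole (isoxazole C3 = C2 with ring B, C4 = C3 with the isopentyl chain, C5 = C4). Then C4a-C8a of ring A is cut, followed by C5-C6, C4a-C5, C3-C4 and C2-C3.
Enabling feature: ring A carries oxygen on the alternating atoms C5, C7 and C8a, so it is a folded 3,5-dioxohexanoate whose C6 is C4a. C4a is bonded to the C4-C3-C2 1,3-dicarbonyl unit. Held as an isoxazole, that unit acidifies the C4a methylene but offers no electrophilic carbonyl and no enolisable C3.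
Chain assembly: ring B is bought. Grignard addition forms C2-C3, oxime dianion acylation forms C3-C4, lateral carboxylation forms C4a-C5, and acylation of a bis(silyl enol ether) of methyl acetoacetate forms C5-C6.
Ring order: the isoxazole comes first, then ring A by Claisen closure of C4a-C8a. Ring C follows by N-O hydrogenolysis and O1-C2 closure with loss of ammonia, and demethylation comes last.
Stereochemistry: the target has no stereocentre and no stereogenic double bond. The only geometry that matters on the way is the E oxime, which is the thermodynamic isomer.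

Key step: step 8

Remark: the two ortho hydroxyl groups of the phloroglucinol made in the key step are equivalent by symmetry, so the labels C5 and C8a become distinct only when ring C closes. The double-bond geometries of the two silyl enol ethers have no consequence and are left open.

Step 1
Reactants: 1 3,4,5-trimethoxybenzonitrile; 2 1-bromo-4-methylpentane
Product: 5 5-methyl-1-(3,4,5-trimethoxyphenyl)hexan-1-one, via 4-methylpentylmagnesium bromide 3 (not isolated), via N-bromomagnesio ketimine 4 (not isolated)
Conditions: Mg, THF, reflux; 1, THF, reflux; then 2 M HCl, rt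
Reagents that add atoms: water, O
Why: Grignard addition to an aromatic nitrile, which has no alpha-protons to lose, stops at the N-magnesio ketimine because this takes up no second equivalent, and aqueous acid hydrolyses it to the aryl alkyl ketone whose alpha-CH2 is the future C3.

Step 2
Reactants: 5 5-methyl-1-(3,4,5-trimethoxyphenyl)hexan-1-one
Product: 6 (E)-5-methyl-1-(3,4,5-trimethoxyphenyl)hexan-1-one oxime
Conditions: NH2OH·HCl, NaOAc, EtOH/H2O, reflux
Reagents that add atoms: hydroxylamine hydrochloride, Cl.NO
Why: Oxime condensation of an aryl n-alkyl ketone favours the E isomer thermodynamically (OH anti to the aryl ring and syn to the alpha-CH2), which is the geometry that the syn-directed lithiation of the next step requires.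

Step 3
Reactants: 6 (E)-5-methyl-1-(3,4,5-trimethoxyphenyl)hexan-1-one oxime; 7 N-methoxy-N-methylacetamide
Product: 10 5-methyl-4-(3-methylbutyl)-3-(3,4,5-trimethoxyphenyl)-1,2-oxazole, via C,O-dilithio oxime 8 (not isolated), via 5-hydroxyisoxazoline 9 (not isolated)
Conditions: n-BuLi (2.2 equiv), THF, 0 °C; 7, 0 °C to rt; then 3 M H2SO4, THF, reflux
Reagents that add atoms: none
Why: In this dilithio-oxime isoxazole synthesis the second lithiation occurs at the alpha-carbon syn to O-Li, the Weinreb-type acyl donor delivers a single acetyl group through a chelated tetrahedral adduct, the beta-keto oxime closes to 9 and acid dehydrates it to the aromatic ring, so nitrogen stays on the aryl-bearing carbon and only one regioisomer can form.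

Step 4
Reactants: 10 5-methyl-4-(3-methylbutyl)-3-(3,4,5-trimethoxyphenyl)-1,2-oxazole
Product: 12 [4-(3-methylbutyl)-3-(3,4,5-trimethoxyphenyl)-1,2-oxazol-5-yl]acetic acid, via 5-lithiomethylisoxazole 11 (not isolated)
Conditions: n-BuLi (1.05 equiv), THF, -78 °C; CO2; then 1 M HCl, 0 °C
Reagents that add atoms: carbon dioxide, O=C=O
Why: Lateral lithiation of a 5-methylisoxazole followed by carboxylation should work because the C5-methyl protons are the most acidic ones (the charge is delocalised through isoxazole C4 onto the ring nitrogen) and no ring proton is left whose removal would open the heterocycle.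

Step 5
Reactants: 13 methyl acetoacetate
Product: 14 methyl 3-(trimethylsilyloxy)but-2-enoate
Conditions: Me3SiCl, Et3N, hexane, rt
Reagents that add atoms: chlorotrimethylsilane, C[Si](C)(C)Cl
Why: O-silylation of the enolised beta-keto ester under amine base (silyl enol ether formation) is a standard operation and masks the ketone for the following gamma-deprotonation.

Step 6
Reactants: 14 methyl 3-(trimethylsilyloxy)but-2-enoate
Product: 15 1-methoxy-1,3-bis(trimethylsilyloxy)buta-1,3-diene
Conditions: LiN(i-Pr)2, THF, -78 °C; Me3SiCl, -78 °C to rt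
Reagents that add atoms: chlorotrimethylsilane, C[Si](C)(C)Cl
Why: Kinetic gamma-deprotonation of the silyloxycrotonate and O-silylation of the dienolate give the 1,3-bis(silyl enol ether), the neutral equivalent of the acetoacetate dianion.

Step 7
Reactants: 12 [4-(3-methylbutyl)-3-(3,4,5-trimethoxyphenyl)-1,2-oxazol-5-yl]acetic acid; 15 1-methoxy-1,3-bis(trimethylsilyloxy)buta-1,3-diene
Product: 17 methyl 6-[4-(3-methylbutyl)-3-(3,4,5-trimethoxyphenyl)-1,2-oxazol-5-yl]-3,5-dioxohexanoate, via isoxazolylacetyl chloride 16 (not isolated)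
Conditions: (COCl)2, DMF (cat.), CH2Cl2, 0 °C to rt, evaporate; 15 (1.5 equiv), CH2Cl2, -78 °C to rt; H2O
Reagents that add atoms: none
Why: After Vilsmeier-type acid chloride formation comes a Mukaiyama-type vinylogous C-acylation, in which 1,3-bis(silyl enol ethers) are known to attack acid chlorides through their terminal carbon without base or Lewis acid to give 3,5-dioxo esters, so the acidic isoxazolyl-CH2-C=O protons, which would quench a lithium dienolate or an acetoacetate dianion, never meet a base.

Step 8
Reactants: 17 methyl 6-[4-(3-methylbutyl)-3-(3,4,5-trimethoxyphenyl)-1,2-oxazol-5-yl]-3,5-dioxohexanoate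
Product: 19 2-[4-(3-methylbutyl)-3-(3,4,5-trimethoxyphenyl)-1,2-oxazol-5-yl]benzene-1,3,5-triol, via 2-isoxazolylcyclohexane-1,3,5-trione 18 (not isolated)
Conditions: Mg(OMe)2 (5 equiv), MeOH, reflux, Ar; then 1 M HCl, 0 °C
Reagents that add atoms: none
Why: Proposed new method: Mg(OMe)2 first turns 17 into its C3/C5 diketonate, and reversible further deprotonation at C6, which is acidified by the C5 carbonyl and by the isoxazol-5-yl group, gives a C4,C6-dianion in which C2 keeps both protons and C1 is therefore still a true ester; C6 adds to C1, methoxide leaves, and trione 18 enolises at once to the phloroglucinolate, which makes the C-C closure irreversible. The closest known reaction types are the biomimetic Claisen cyclisation of 3,5,7-trioxo esters to acylphloroglucinols and the Dieckmann-type closure of 6-aryl-5-oxohexanoates to 2-arylcyclohexane-1,3-diones; new here is an isoxazole as the activating group at the terminus of a 3,5-dioxo ester. The one ring (ring A, bond C4a-C8a, chain C6 to C1) closes in the favoured 6-(enolendo)-exo-trig mode, every other C-C closure inside the chain would give a four-membered ring, and the aldol mode of the parent triketo esters (C2 onto C7) is shut off because that carbon is isoxazole C5 and no carbonyl. No stereocentre is formed. The selectivity needed is C- over O-acylation (the rival is lactonisation through the C5 enolate oxygen to a 4-hydroxy-2-pyranone); in the substrate it rests on the isoxazole-acidified C6-H, which makes the carbon nucleophile available under equilibrating conditions, and on aromatisation as the only irreversible exit, and Mg(OMe)2 in MeOH supports it because this reagent holds beta-polycarbonyl esters open as chelates and methanolyses acylpyranones back to them. Amide bases in excess are avoided, since a C2,C4,C6-trianion would turn C1 into an ester enolate and switch the electrophile off, and the matched MeOH/methyl ester pair makes transesterification harmless.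

Step 9
Reactants: 19 2-[4-(3-methylbutyl)-3-(3,4,5-trimethoxyphenyl)-1,2-oxazol-5-yl]benzene-1,3,5-triol
Product: 21 5,7-dihydroxy-3-(3-methylbutyl)-2-(3,4,5-trimethoxyphenyl)-4H-chromen-4-one, via Z-enaminoketone 20 (not isolated)
Conditions: H2 (3 bar), 10% Pd/C, EtOH, rt; filter; HCl (conc.), EtOH, reflux
Reagents that add atoms: none
Why: Hydrogenolysis of the weak isoxazole N-O bond gives the hydrogen-bonded Z beta-amino enone, a vinylogous amide that resists further reduction, and in hot acid either of the two equivalent ortho phenols adds to the iminium-like C2 and ammonia leaves (addition-elimination closing the six-membered ring C), which is the established unmasking of 5-(2-hydroxyaryl)isoxazoles to chromones.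

Step 10
Reactants: 21 5,7-dihydroxy-3-(3-methylbutyl)-2-(3,4,5-trimethoxyphenyl)-4H-chromen-4-one
Product: 22 asplenetin, 5,7-dihydroxy-3-(3-methylbutyl)-2-(3,4,5-trihydroxyphenyl)-4H-chromen-4-one
Conditions: BBr3 (8 equiv), CH2Cl2, -78 °C to rt; then H2O, 0 °C
Reagents that add atoms: none
Why: Aryl methyl ether cleavage with BBr3 is routine for polymethoxyflavones, the chromone, the free phenols (held as borates) and the saturated side chain are inert, and hydrolysis releases the pyrogallol ring.

Compound list
1 | 3,4,5-trimethoxybenzonitrile | COc1cc(C#N)cc(OC)c1OC | starting material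
2 | 1-bromo-4-methylpentane | CC(C)CCCBr | starting material
3 | 4-methylpentylmagnesium bromide | CC(C)CCC[Mg]Br | intermediate
4 | N-bromomagnesio ketimine of 5 | CC(C)CCCC(=N[Mg]Br)c1cc(OC)c(OC)c(OC)c1 | intermediate
5 | 5-methyl-1-(3,4,5-trimethoxyphenyl)hexan-1-one | CC(C)CCCC(=O)c1cc(OC)c(OC)c(OC)c1 | intermediate
6 | (E)-5-methyl-1-(3,4,5-trimethoxyphenyl)hexan-1-one oxime | CC(C)CCC/C(=N\O)c1cc(OC)c(OC)c(OC)c1 | intermediate
7 | N-methoxy-N-methylacetamide | CON(C)C(C)=O | starting material
8 | C(alpha),O-dilithio derivative of oxime 6 | CC(C)CCC([Li])/C(=N\O[Li])c1cc(OC)c(OC)c(OC)c1 | intermediate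
9 | 5-methyl-4-(3-methylbutyl)-3-(3,4,5-trimethoxyphenyl)-4,5-dihydro-1,2-oxazol-5-ol (mixture of diastereomers, both centres lost on dehydration) | CC(C)CCC1C(c2cc(OC)c(OC)c(OC)c2)=NOC1(C)O | intermediate
10 | 5-methyl-4-(3-methylbutyl)-3-(3,4,5-trimethoxyphenyl)-1,2-oxazole | Cc1onc(-c2cc(OC)c(OC)c(OC)c2)c1CCC(C)C | intermediate
11 | 5-(lithiomethyl)-4-(3-methylbutyl)-3-(3,4,5-trimethoxyphenyl)-1,2-oxazole | [Li]Cc1onc(-c2cc(OC)c(OC)c(OC)c2)c1CCC(C)C | intermediate
12 | [4-(3-methylbutyl)-3-(3,4,5-trimethoxyphenyl)-1,2-oxazol-5-yl]acetic acid | OC(=O)Cc1onc(-c2cc(OC)c(OC)c(OC)c2)c1CCC(C)C | intermediate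
13 | methyl acetoacetate | COC(=O)CC(C)=O | starting material
14 | methyl 3-(trimethylsilyloxy)but-2-enoate (geometry open) | COC(=O)C=C(C)O[Si](C)(C)C | intermediate
15 | 1-methoxy-1,3-bis(trimethylsilyloxy)buta-1,3-diene (geometry open) | COC(O[Si](C)(C)C)=CC(=C)O[Si](C)(C)C | intermediate
16 | [4-(3-methylbutyl)-3-(3,4,5-trimethoxyphenyl)-1,2-oxazol-5-yl]acetyl chloride | ClC(=O)Cc1onc(-c2cc(OC)c(OC)c(OC)c2)c1CCC(C)C | intermediate
17 | methyl 6-[4-(3-methylbutyl)-3-(3,4,5-trimethoxyphenyl)-1,2-oxazol-5-yl]-3,5-dioxohexanoate | COC(=O)CC(=O)CC(=O)Cc1onc(-c2cc(OC)c(OC)c(OC)c2)c1CCC(C)C | intermediate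
18 | 2-[4-(3-methylbutyl)-3-(3,4,5-trimethoxyphenyl)-1,2-oxazol-5-yl]cyclohexane-1,3,5-trione | CC(C)CCc1c(-c2cc(OC)c(OC)c(OC)c2)noc1C1C(=O)CC(=O)CC1=O | intermediate
19 | 2-[4-(3-methylbutyl)-3-(3,4,5-trimethoxyphenyl)-1,2-oxazol-5-yl]benzene-1,3,5-triol | CC(C)CCc1c(-c2cc(OC)c(OC)c(OC)c2)noc1-c1c(O)cc(O)cc1O | intermediate
20 | (Z)-3-amino-2-(3-methylbutyl)-1-(2,4,6-trihydroxyphenyl)-3-(3,4,5-trimethoxyphenyl)prop-2-en-1-one | CC(C)CC/C(C(=O)c1c(O)cc(O)cc1O)=C(/N)c1cc(OC)c(OC)c(OC)c1 | intermediate
21 | 5,7-dihydroxy-3-(3-methylbutyl)-2-(3,4,5-trimethoxyphenyl)-4H-chromen-4-one | CC(C)CCc1c(-c2cc(OC)c(OC)c(OC)c2)oc2cc(O)cc(O)c2c1=O | intermediate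
22 | asplenetin, 5,7-dihydroxy-3-(3-methylbutyl)-2-(3,4,5-trihydroxyphenyl)-4H-chromen-4-one | CC(C)CCc1c(-c2cc(O)c(O)c(O)c2)oc2cc(O)cc(O)c2c1=O | target

Total step count: 10.
Longest linear sequence: 8 steps (steps 1 to 4 and 7 to 10, from 1 and 2). Steps 5 and 6 form a two-step side branch.

Steps most likely to fail

**Step 8.**
- Lactonisation through the enolate oxygen may outrun the carbon closure.
- The magnesium chelate draws the C3 and C5 oxygens together and thereby holds C2 and C6 apart, so folding may be slow.
- Methoxide may cut the chain by retro-Claisen scission.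

The fallback gives up the folding and buys ring A as an arene. It sets out from ketone 5. Its lithium enolate (LiN(SiMe3)2, THF, -78 °C) is C-acylated with commercial 2,4,6-trimethoxybenzoyl chloride in a crossed Claisen-type acylation. This gives 2-(3-methylbutyl)-1-(2,4,6-trimethoxyphenyl)-3-(3,4,5-trimethoxyphenyl)propane-1,3-dione F1. BBr3 in CH2Cl2 removes all six methyl groups to give the hexahydroxy diketone F2. In warm aqueous-methanolic HCl an ortho phenol of F2 cyclodehydrates onto the carbonyl next to ring B, the classical 1,3-diketone closure of flavones. The fallback comes back to the route at target 22.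

**Step 7.**
- The diene may attack through its central carbon or through oxygen.
- The acid chloride may lose HCl and go on through ketene chemistry.
- The product may lactonise during purification.

The fallback replaces the silyl dienol ether by a dioxinone dienolate and an amide acyl donor. It sets out from acid 12. Carbonyldiimidazole and then MeNHOMe·HCl give the N-methoxy-N-methylamide F3. The lithium dienolate of commercial 2,2,6-trimethyl-4H-1,3-dioxin-4-one (LiN(SiMe3)2, THF, -78 °C) is acylated at its gamma-carbon to give the keto-dioxinone F4. Three equivalents of dienolate are used so that the acidic CH2 groups of donor and product are paid for. Heating F4 in toluene with an excess of MeOH releases acetone by retro-hetero-Diels-Alder reaction. The acylketene F5 so formed is trapped by MeOH, which comes back to the route at 17.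

**Step 3.**
- Proton transfer from the acetyl donor to the dianion may compete with acylation.
- Lithiation at the secondary alpha-carbon may be incomplete.
- The oxime may hydrolyse in the hot acid.

The fallback closes the isoxazole by oxidative O-C bond formation instead of acylation and dehydration. It sets out from ketone 5. LiN(i-Pr)2 and then acetaldehyde give the aldol adduct F6. p-TsOH in refluxing toluene dehydrates it to the (E)-ethylidene ketone F7. NH2OH·HCl in pyridine/EtOH gives the enone oxime F8. The iodine-mediated oxidative cyclisation of alpha,beta-unsaturated oximes (I2, KI, NaHCO3, THF/H2O, reflux) then comes back to the route at 10.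

Further compounds
F1 | step 8 | 2-(3-methylbutyl)-1-(2,4,6-trimethoxyphenyl)-3-(3,4,5-trimethoxyphenyl)propane-1,3-dione (racemic, enolisable) | CC(C)CCC(C(=O)c1c(OC)cc(OC)cc1OC)C(=O)c1cc(OC)c(OC)c(OC)c1
F2 | step 8 | 2-(3-methylbutyl)-1-(2,4,6-trihydroxyphenyl)-3-(3,4,5-trihydroxyphenyl)propane-1,3-dione (racemic, enolisable) | CC(C)CCC(C(=O)c1c(O)cc(O)cc1O)C(=O)c1cc(O)c(O)c(O)c1
F3 | step 7 | N-methoxy-N-methyl-2-[4-(3-methylbutyl)-3-(3,4,5-trimethoxyphenyl)-1,2-oxazol-5-yl]acetamide | CON(C)C(=O)Cc1onc(-c2cc(OC)c(OC)c(OC)c2)c1CCC(C)C
F4 | step 7 | 2,2-dimethyl-6-{3-[4-(3-methylbutyl)-3-(3,4,5-trimethoxyphenyl)-1,2-oxazol-5-yl]-2-oxopropyl}-4H-1,3-dioxin-4-one | CC(C)CCc1c(-c2cc(OC)c(OC)c(OC)c2)noc1CC(=O)CC1=CC(=O)OC(C)(C)O1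
F5 | step 7 | acylketene, 6-[4-(3-methylbutyl)-3-(3,4,5-trimethoxyphenyl)-1,2-oxazol-5-yl]hex-1-ene-1,3,5-trione | CC(C)CCc1c(-c2cc(OC)c(OC)c(OC)c2)noc1CC(=O)CC(=O)C=C=O
F6 | step 3 | 2-(1-hydroxyethyl)-5-methyl-1-(3,4,5-trimethoxyphenyl)hexan-1-one (mixture of diastereomers) | CC(C)CCC(C(C)O)C(=O)c1cc(OC)c(OC)c(OC)c1
F7 | step 3 | (E)-2-ethylidene-5-methyl-1-(3,4,5-trimethoxyphenyl)hexan-1-one | C/C=C(\CCC(C)C)C(=O)c1cc(OC)c(OC)c(OC)c1
F8 | step 3 | (E)-2-ethylidene-5-methyl-1-(3,4,5-trimethoxyphenyl)hexan-1-one oxime (C=N geometry open) | C/C=C(\CCC(C)C)C(=NO)c1cc(OC)c(OC)c(OC)c1
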